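All runs come from a simulation from invented constants.

A closed flask loses no material: counted by the starting material in them, its species sum to the charge. This mass balance allows working with w, the fraction of the charge not in homo dimer.

| flask | starting material | remark | time |
|---|---|---|---|
| red | 0.14 M | run made earlier |  |
| grey | 0.22 M | run made earlier |  |
| flask | 0.10 M |  | 12 min |

| run | time / min | over-reaction product / % | homo dimer / % |
|---|---|---|---|
| red | 1.50 | 0.3 | 43.9 |
| red | 4.00 | 1.3 | 58.9 |
| red | 8.00 | 2.7 | 65.1 |
| red | 12.0 | 1.5 | 67.4 |
| grey | 1.50 | 0 | 53.6 |
| grey | 4.00 | 0.6 | 68.8 |
| grey | 8.00 | 0.7 | 73.9 |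
| grey | 12.0 | 1.6 | 74.6 |

(each reading ± 0.5 percentage points)

- a species is counted by the starting material in it: one homo dimer counts as two
- the numbers in the tables scatter with a standard deviation of 0.5 percentage points

* concentration of over-reaction product at 12 min, in M
* concentration of homo dimer at 12 min, in M
* concentration of isomer of the product B at 12 min, in M

At 12.0 min, w is 32.6% in the red run and 25.4% in the grey run. Treating dimerisation as an apparent second-order loss of w, the reciprocal of w minus one, divided by the charged [starting material], gives the dimerisation dose S at that time, read as 14.8 L mol⁻¹ for the red run, against 13.4 L mol⁻¹ for the grey run. The red value is used, since its charge lies closer to the flask's. For the flask, S gives w = 40.4%, so [homo dimer] is 0.0298 M, and the other species, isomer of the product B among them, share 0.0404 M.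

The forecast gives 0.002 M of over-reaction product, 0.031 M of homo dimer, somewhat more than reckoned here, and 0.003 M of isomer of the product B, the last as “a guessed minor share of the first-order branch”.

The flask gives 0.00221 M of over-reaction product, 0.0303 M of homo dimer and 0.0258 M of isomer of the product B.

    starting material ⇌ target (K = 0.110, k = 0.0363 s⁻¹)
    target ⇌ isomer of the product A (K = 2.42, k = 0.00125 s⁻¹)
    target → over-reaction product (k = 0.00123 s⁻¹)
    target ⇌ isomer of the product B (K = 30.0, k = 0.0197 s⁻¹)
    2 starting material → homo dimer (k = 0.0467 L mol⁻¹ s⁻¹)

The flask's [isomer of the product B] is 0.0258 M, which is 63.9% of the share reckoned from w. Target and isomer of the product B relax by their own step alone with a half-life of 0.568 min, both ways together, short against 12 min. A second flask, charged with 0.025 M of starting material and read at the same time, gets w = 73.0% from S. Computed, it holds 31.0% of its charge as homo dimer, so w = 69.0%, and [homo dimer] is 0.00387 M.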